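**Assumption:** the target has no stereogenic centre, so "single enantiomer" is taken to mean the single (E)-enone isomer drawn. The route is a paper design and has not been run.

## Retrosynthetic overview
1. Target 7 ⇒ licochalcone A (6) by late-stage, regioselective ortho C–H oxygenation of the B-ring phenol (IBX, then reduction). This is the bold step: it removes any need to differentiate three pyrogallol oxygens or use protecting groups.
2. 6 ⇒ aryl bromide 4 + an aryl vinyl ketone (unmasked in situ from β-chloroketone 5) by a Mizoroki–Heck Ar–Cβ disconnection, in place of the usual Claisen–Schmidt aldol.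
3. 4 ⇒ aryl prenyl ether 3 by aromatic Claisen rearrangement; the bromine blocks the para position and later serves as the Heck handle. 3 ⇒ 4-bromo-3-methoxyphenol (1) + prenyl bromide (2).
4. No rings are formed; both arenes are purchased. The only stereo-element, the E-alkene, is set in the Heck step.

## Route

**Step 1**
Reactants: 1, 4-bromo-3-methoxyphenol; 2, prenyl bromide (1-bromo-3-methylbut-2-ene)
Product: 3, 1-bromo-2-methoxy-4-[(3-methylbut-2-en-1-yl)oxy]benzene
Conditions: K2CO3 (2 equiv), 2 (1.2 equiv), acetone, reflux
Reagents that add atoms: prenyl bromide, CC(C)=CCBr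
Why: Williamson ether synthesis; the phenoxide is O-alkylated by SN2 at the primary allylic bromide, and the aryl bromide is inert.

**Step 2**
Reactants: 3, 1-bromo-2-methoxy-4-[(3-methylbut-2-en-1-yl)oxy]benzene
Product: 4, 4-bromo-5-methoxy-2-(2-methylbut-3-en-2-yl)phenol
Conditions: EtOH/H2O (4:1), degassed, 140 °C, sealed tube
Reagents that add atoms: none
Why: Protic-solvent-accelerated aromatic Claisen ([3,3]-sigmatropic) rearrangement with allyl inversion delivers the 1,1-dimethylallyl group to the less hindered ortho carbon (para to OMe, not the carbon flanked by two oxygens), and the para bromine prevents onward Cope migration.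

**Step 3**
Reactants: 4, 4-bromo-5-methoxy-2-(2-methylbut-3-en-2-yl)phenol; 5, 3-chloro-1-(4-hydroxyphenyl)propan-1-one (1.5 equiv)
Product: 6, licochalcone A, (E)-3-[4-hydroxy-2-methoxy-5-(2-methylbut-3-en-2-yl)phenyl]-1-(4-hydroxyphenyl)prop-2-en-1-one
Conditions: Pd(OAc)2 (5 mol%), P(t-Bu)3·HBF4 (10 mol%), Cy2NMe (4 equiv), BHT (cat.), 1,4-dioxane, 90 °C, Ar
Reagents that add atoms: 3-chloro-1-(4-hydroxyphenyl)propan-1-one, O=C(CCCl)c1ccc(O)cc1 (loses HCl)
Why: Domino E1cB dehydrochlorination/Mizoroki–Heck reaction: the amine unmasks 4-hydroxyphenyl vinyl ketone at low concentration, the electron-rich bulky-phosphine Pd(0) inserts into the Ar–Br bond, and syn-insertion/syn-β-hydride elimination gives only the E-enone, while the hindered unactivated 1,1-dimethylallyl alkene does not compete with the enone.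

**Step 4**
Reactants: 6, licochalcone A
Product: 7, target, (E)-3-[3,4-dihydroxy-2-methoxy-5-(2-methylbut-3-en-2-yl)phenyl]-1-(4-hydroxyphenyl)prop-2-en-1-one
Conditions: IBX (1.1 equiv), DMF, 0 °C → rt, dark; then aq. Na2S2O4 (excess), rt, under Ar
Reagents that add atoms: IBX (2-iodoxybenzoic acid), O=C1OI(=O)(O)c2ccccc12 (delivers one O)
Why: IBX phenol ortho-oxygenation (dearomatization to the o-quinone, then dithionite reduction to the catechol): oxygen is delivered intramolecularly from the I(V)–phenolate to the only free ortho carbon of the B-ring phenol, which is further activated by the adjacent OMe, while the para-acyl A-ring phenol is too electron-poor to react; the enone and terminal alkene are untouched and the E-geometry is retained.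

## Compound list
1 | 4-bromo-3-methoxyphenol | COc1cc(O)ccc1Br | starting material
2 | prenyl bromide (1-bromo-3-methylbut-2-ene) | CC(C)=CCBr | starting material
3 | 1-bromo-2-methoxy-4-[(3-methylbut-2-en-1-yl)oxy]benzene | COc1cc(OCC=C(C)C)ccc1Br | intermediate
4 | 4-bromo-5-methoxy-2-(2-methylbut-3-en-2-yl)phenol | C=CC(C)(C)c1cc(Br)c(OC)cc1O | intermediate
5 | 3-chloro-1-(4-hydroxyphenyl)propan-1-one | O=C(CCCl)c1ccc(O)cc1 | starting material
6 | licochalcone A, (E)-3-[4-hydroxy-2-methoxy-5-(2-methylbut-3-en-2-yl)phenyl]-1-(4-hydroxyphenyl)prop-2-en-1-one | C=CC(C)(C)c1cc(/C=C/C(=O)c2ccc(O)cc2)c(OC)cc1O | intermediate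
7 | (E)-3-[3,4-dihydroxy-2-methoxy-5-(2-methylbut-3-en-2-yl)phenyl]-1-(4-hydroxyphenyl)prop-2-en-1-one (InflamNat IN0234) | C=CC(C)(C)c1cc(/C=C/C(=O)c2ccc(O)cc2)c(OC)c(O)c1O | target

## Summary
Total steps: 4, with no protecting groups.
Longest linear sequence: 4 steps (1 → 3 → 4 → 6 → 7).

**Three steps most likely to fail, with fallbacks:**
1. **Step 4 (IBX oxygenation).** Risks are competing oxidation of the A-ring phenol, over-oxidation, or decomposition of the enone-conjugated o-quinone. Fallback: install the oxygen before the enone exists. Ortho-formylate bromophenol 4 (MgCl2/Et3N/paraformaldehyde) at the carbon between OH and OMe, convert the aldehyde to the catechol by Dakin oxidation (H2O2/NaOH), mask it as the bis-TBS ether, then run the Heck step and remove silyl groups with fluoride.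
2. **Step 3 (domino dehydrochlorination/Heck).** Risks are slow oxidative addition of the very electron-rich bromophenol, and oxa-Michael addition or polymerisation of the vinyl ketone. Fallback: abandon the Ar–Cβ coupling. Protect 4 as its TBS ether, do Br/Li exchange and DMF formylation to the benzaldehyde, then a Claisen–Schmidt condensation with 4'-hydroxyacetophenone (KOH, EtOH) to reach 6.
3. **Step 2 (aromatic Claisen).** Risks are the regioisomer from migration to the carbon between the two oxygens, abnormal Claisen rearrangement, or cyclisation of the ortho-allylphenol to a dihydrobenzofuran. Fallback: make the aryl–C(quaternary) bond by cross-coupling instead. Iodinate 1 ortho to OH/para to OMe (NIS), then carry out a C–I-selective, branch (γ)-selective Pd-catalysed Suzuki–Miyaura coupling with prenyl-Bpin to give 4 directly.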